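**Assumption:** CNP0172182.1 is taken exactly as the given SMILES: all eight stereocentres R, all three esters angelates [(Z)-2-methylbut-2-enoates]. Locants used below: ring C1–C6 (C1 carries the side chain, C4 the methyl), side chain C7(=CH2)–C8–C9–C10–C11. α = ring face of the C1 side chain (also C4–OH, C5–OH, C6–O); β = opposite face (C2–O, C3–O, C4–CH3).

## Retrosynthetic overview

1. Last bond C7–C8: electroreductive Ni/Cr (Nozaki–Hiyama–Kishi-type) union of a fully functionalised ring alkenyl triflate with a γ-lactol; C10 sets C8 (1,3-anti).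
2. The carbocycle is bought as (R)-carvone (its stereocentre becomes C1); the isopropenyl group becomes the alkenyl triflate (ozonolysis, kinetic enol triflation).
3. Ring oxygens, each set by its neighbour: C6 (Rubottom, then Mitsunobu inversion with angelic acid), C5 (Luche), C4 (photochemical hydroxy-directed singlet-oxygen ene), C2/C3 (Woodward–Prévost cis-hydroxy-angeloyloxylation).
4. Lactol from D-malic acid (C10): dioxolanone, MeMgBr, lactonisation, angeloylation, disiamylborane.
5. Ring order: no carbocycle is built; the only ring formed is the temporary oxolane of the side-chain piece, which opens again in the final coupling.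

## Route

Step 1
Reactants: 1 (R)-(−)-carvone
Product: 3 (5S,6S)-6-[(tert-butyldimethylsilyl)oxy]-2-methyl-5-(prop-1-en-2-yl)cyclohex-2-en-1-one, via cross-conjugated silyl dienol ether 2 (not isolated)
Conditions: TBSOTf, Et3N, CH2Cl2, 0 °C; then mCPBA (1.05 equiv), NaHCO3, CH2Cl2, −20 °C to rt
Reagents that add atoms: TBSOTf CC(C)(C)[Si](C)(C)OS(=O)(=O)C(F)(F)F; mCPBA O=C(OO)c1cccc(Cl)c1
Why: Rubottom oxidation: the peracid epoxidises the electron-rich enol ether C5=C6 (not the isopropenyl group) on the β face, anti to the adjacent C1 substituent, and 1,4-silyl shift gives the trans α'-silyloxy enone, so C1 sets C6.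

Step 2
Reactants: 3 (5S,6S)-6-[(tert-butyldimethylsilyl)oxy]-2-methyl-5-(prop-1-en-2-yl)cyclohex-2-en-1-one
Product: 4 (5R,6S)-5-acetyl-6-[(tert-butyldimethylsilyl)oxy]-2-methylcyclohex-2-en-1-one
Conditions: O3 (1.0 equiv), CH2Cl2/MeOH, −78 °C; then Me2S, −78 °C to rt
Reagents that add atoms: ozone [O-][O+]=O
Why: Ozonolysis is chemoselective for the electron-rich 1,1-disubstituted alkene over the electron-poor enone; no stereocentre is touched.

Step 3
Reactants: 4 (5R,6S)-5-acetyl-6-[(tert-butyldimethylsilyl)oxy]-2-methylcyclohex-2-en-1-one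
Product: 5 1-[(1R,6S)-6-[(tert-butyldimethylsilyl)oxy]-4-methyl-5-oxocyclohex-3-en-1-yl]ethenyl trifluoromethanesulfonate
Conditions: KN(SiMe3)2 (1.1 equiv) added to 4 and PhNTf2 in THF, −78 °C; then aq. HCl (0.5 M), 0 °C
Reagents that add atoms: PhNTf2 O=S(=O)(N(c1ccccc1)S(=O)(=O)C(F)(F)F)C(F)(F)F
Why: Kinetic enolate O-triflation: the bulky amide removes a methyl proton of the acetyl group (the only other ring α-proton, C6–H, is hindered and deactivated by the silyloxy group) and the enolate is trapped in situ.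

Step 4
Reactants: 5 1-[(1R,6S)-6-[(tert-butyldimethylsilyl)oxy]-4-methyl-5-oxocyclohex-3-en-1-yl]ethenyl trifluoromethanesulfonate
Product: 6 1-[(1R,6S)-6-hydroxy-4-methyl-5-oxocyclohex-3-en-1-yl]ethenyl trifluoromethanesulfonate
Conditions: HF·pyridine, THF/pyridine, 0 °C to rt
Reagents that add atoms: none
Why: Fluoride-mediated desilylation under mildly acidic conditions leaves the alkenyl triflate, the enone and the α-ketol stereocentre intact.

Step 5
Reactants: 6 1-[(1R,6S)-6-hydroxy-4-methyl-5-oxocyclohex-3-en-1-yl]ethenyl trifluoromethanesulfonate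
Product: 7 (1R,6R)-3-methyl-2-oxo-6-{1-[(trifluoromethanesulfonyl)oxy]ethenyl}cyclohex-3-en-1-yl (2Z)-2-methylbut-2-enoate
Conditions: angelic acid, PPh3, DIAD, toluene, 0 °C to rt
Reagents that add atoms: angelic acid C/C=C(/C)C(=O)O
Why: Mitsunobu esterification: SN2 displacement at the carbonyl-activated C6 carbinol inverts it, placing the angelate cis (α) to the C1 substituent under neutral conditions that do not isomerise the (Z)-alkene.

Step 6
Reactants: 7 (1R,6R)-3-methyl-2-oxo-6-{1-[(trifluoromethanesulfonyl)oxy]ethenyl}cyclohex-3-en-1-yl (2Z)-2-methylbut-2-enoate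
Product: 8 (1R,2S,6R)-2-hydroxy-3-methyl-6-{1-[(trifluoromethanesulfonyl)oxy]ethenyl}cyclohex-3-en-1-yl (2Z)-2-methylbut-2-enoate
Conditions: NaBH4, CeCl3·7H2O, MeOH, −78 °C; AcOH quench at −78 °C
Reagents that add atoms: none
Why: Luche 1,2-reduction: hydride adds axially from the β face, antiperiplanar to the axial C6–O bond (Felkin–Anh polar model), giving the α (equatorial) C5–OH cis to the C6 ester; the cold acidic quench prevents acyl migration.

Step 7
Reactants: 8 (1R,2S,6R)-2-hydroxy-3-methyl-6-{1-[(trifluoromethanesulfonyl)oxy]ethenyl}cyclohex-3-en-1-yl (2Z)-2-methylbut-2-enoate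
Product: 10 (1R,2R,3S,6R)-2,3-dihydroxy-3-methyl-6-{1-[(trifluoromethanesulfonyl)oxy]ethenyl}cyclohex-4-en-1-yl (2Z)-2-methylbut-2-enoate, via tertiary allylic hydroperoxide 9 (not isolated)
Conditions: O2, meso-tetraphenylporphyrin (1 mol %), white LEDs, CH2Cl2, −20 °C; then PPh3, −20 °C to rt
Reagents that add atoms: dioxygen O=O
Why: Photosensitised Schenck ene reaction of singlet oxygen, hydroxy-directed: the perepoxide hydrogen-bonded to the C5–OH on the α face abstracts the pseudoaxial α C2–H and bonds to C4, giving the α tertiary hydroperoxide (C4 set by C5) with the alkene moved to C2=C3, and PPh3 reduces the O–O bond; the triflate and angelate alkenes are too electron-poor to react.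

Step 8
Reactants: 10 (1R,2R,3S,6R)-2,3-dihydroxy-3-methyl-6-{1-[(trifluoromethanesulfonyl)oxy]ethenyl}cyclohex-4-en-1-yl (2Z)-2-methylbut-2-enoate
Product: 13 (1R,2R,3R,4R,5R,6R)-2,3,6-trihydroxy-2-methyl-5-{1-[(trifluoromethanesulfonyl)oxy]ethenyl}cyclohexane-1,4-diyl bis[(2Z)-2-methylbut-2-enoate], via trans-iodo angelate 11 (not isolated), via cis-fused acyloxonium ion 12 (not isolated)
Conditions: I2 (1.05 equiv), pre-formed AgO2CC(CH3)=CHCH3 (silver angelate, 2.2 equiv), toluene, dark, 0 °C to rt; then H2O (2 equiv), 45 °C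
Reagents that add atoms: silver angelate C/C=C(/C)C(=O)[O-].[Ag+]; water O
Why: Woodward–Prévost cis-hydroxylation run with silver angelate: the α iodonium ion is opened trans-diaxially by angelate at C3 from the β face (the competing axial attack at C2 from the α face is blocked by the axial C4–OH and C6 ester), silver-assisted neighbouring-group displacement of iodide gives the β cis-fused acyloxonium ion, and its hydrolysis leaves the ester on the axial C3 oxygen and a free equatorial C2–OH, so the ring centres set C2 and C3.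

Step 9
Reactants: 14 D-malic acid [(R)-2-hydroxybutanedioic acid]
Product: 15 2-[(4R)-2,2-dimethyl-5-oxo-1,3-dioxolan-4-yl]acetic acid
Conditions: 2,2-dimethoxypropane, PPTS (cat.), rt
Reagents that add atoms: 2,2-dimethoxypropane COC(C)(C)OC
Why: Acid-catalysed acetalisation closes the five-membered dioxolanone on the α-hydroxy acid only, which differentiates the two carboxyl groups without touching the stereocentre.

Step 10
Reactants: 15 2-[(4R)-2,2-dimethyl-5-oxo-1,3-dioxolan-4-yl]acetic acid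
Product: 17 (4R)-4-hydroxy-5,5-dimethyloxolan-2-one, via open-chain dihydroxy acid 16 (not isolated)
Conditions: MeMgBr (5 equiv), THF, −20 to 0 °C; then aq. HCl (2 M), rt
Reagents that add atoms: methylmagnesium bromide C[Mg]Br
Why: Grignard double addition to the activated dioxolanone carbonyl (the magnesium carboxylate is inert) builds the C11 dimethyl carbinol, and acidification lactonises the γ-hydroxy acid; the C10 stereocentre is untouched.

Step 11
Reactants: 17 (4R)-4-hydroxy-5,5-dimethyloxolan-2-one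
Product: 18 (3R)-2,2-dimethyl-5-oxooxolan-3-yl (2Z)-2-methylbut-2-enoate
Conditions: angelic acid, 2,4,6-trichlorobenzoyl chloride, Et3N, toluene, rt; then 17, DMAP (cat.), 60 °C
Reagents that add atoms: angelic acid C/C=C(/C)C(=O)O
Why: Yamaguchi esterification through the mixed anhydride acylates the hindered secondary alcohol, a protocol chosen because it transfers the angeloyl group without Z-to-E isomerisation.

Step 12
Reactants: 18 (3R)-2,2-dimethyl-5-oxooxolan-3-yl (2Z)-2-methylbut-2-enoate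
Product: 19 (3R)-5-hydroxy-2,2-dimethyloxolan-3-yl (2Z)-2-methylbut-2-enoate (anomer mixture)
Conditions: disiamylborane (2.5 equiv, made in the flask from BH3·THF and 2-methylbut-2-ene), THF, 0 °C to rt; then H2O, pH 7 buffer (NaH2PO4/Na2HPO4)
Reagents that add atoms: none
Why: Disiamylborane reduction of a γ-lactone to the lactol is chemoselective: ordinary esters and the hindered, electron-poor trisubstituted alkene of the angelate do not react.

Step 13
Reactants: 13 (1R,2R,3R,4R,5R,6R)-2,3,6-trihydroxy-2-methyl-5-{1-[(trifluoromethanesulfonyl)oxy]ethenyl}cyclohexane-1,4-diyl bis[(2Z)-2-methylbut-2-enoate]; 19 (3R)-5-hydroxy-2,2-dimethyloxolan-3-yl (2Z)-2-methylbut-2-enoate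
Product: 21 CNP0172182.1 [(1R,2R,3R,4R,5R,6R)-2,3,6-trihydroxy-5-{(3R,5R)-3,6-dihydroxy-6-methyl-5-{[(2Z)-2-methylbut-2-enoyl]oxy}hept-1-en-2-yl}-2-methylcyclohexane-1,4-diyl bis[(2Z)-2-methylbut-2-enoate]], via ring-opened hydroxy aldehyde 20 (not isolated)
Conditions: 19 (1.5 equiv), CrCl2 (20 mol %), NiCl2·DME (5 mol %), neocuproine (5 mol %), LiCl, DMF, undivided cell, Al anode, Ni-foam cathode, 3 mA (2.5 F/mol), rt; then aq. KNaC4H4O6
Reagents that add atoms: none
Why: Proposed new method: a chromium-catalysed electroreductive Nozaki–Hiyama–Kishi alkenylation run directly on a γ-lactol and an unprotected polyol alkenyl triflate; the cathode regenerates divalent chromium, which reduces the nickel catalyst to zerovalent nickel for oxidative addition into the C–OTf bond of 13, transmetalation gives an alkenyl species of trivalent chromium that tolerates free hydroxyls and esters, Al3+ from the sacrificial anode opens lactol 19 to aldehyde 20 and later frees chromium from the product alkoxide (in place of a chlorosilane or Cp2ZrCl2, which would cap the lactol), and addition to the β-acyloxy aldehyde is 1,3-anti (Cram–Reetz chelate and Evans polar model agree) so that C10 sets C8 as R; the closest known reactions are the electrochemical NHK coupling of alkenyl (pseudo)halides with free aldehydes and the stoichiometric CrCl2/NiCl2 NHK reaction.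

## Compound list

1 | (R)-(−)-carvone | C=C(C)[C@@H]1CC=C(C)C(=O)C1 | starting material
2 | tert-butyl(dimethyl){[(3R)-6-methyl-3-(prop-1-en-2-yl)cyclohexa-1,5-dien-1-yl]oxy}silane (cross-conjugated silyl dienol ether of 1) | C=C(C)[C@@H]1CC=C(C)C(O[Si](C)(C)C(C)(C)C)=C1 | intermediate
3 | (5S,6S)-6-[(tert-butyldimethylsilyl)oxy]-2-methyl-5-(prop-1-en-2-yl)cyclohex-2-en-1-one (silyloxy trans to isopropenyl) | C=C(C)[C@@H]1CC=C(C)C(=O)[C@H]1O[Si](C)(C)C(C)(C)C | intermediate
4 | (5R,6S)-5-acetyl-6-[(tert-butyldimethylsilyl)oxy]-2-methylcyclohex-2-en-1-one | CC(=O)[C@@H]1CC=C(C)C(=O)[C@H]1O[Si](C)(C)C(C)(C)C | intermediate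
5 | 1-[(1R,6S)-6-[(tert-butyldimethylsilyl)oxy]-4-methyl-5-oxocyclohex-3-en-1-yl]ethenyl trifluoromethanesulfonate | C=C(OS(=O)(=O)C(F)(F)F)[C@@H]1CC=C(C)C(=O)[C@H]1O[Si](C)(C)C(C)(C)C | intermediate
6 | 1-[(1R,6S)-6-hydroxy-4-methyl-5-oxocyclohex-3-en-1-yl]ethenyl trifluoromethanesulfonate | C=C(OS(=O)(=O)C(F)(F)F)[C@@H]1CC=C(C)C(=O)[C@H]1O | intermediate
7 | (1R,6R)-3-methyl-2-oxo-6-{1-[(trifluoromethanesulfonyl)oxy]ethenyl}cyclohex-3-en-1-yl (2Z)-2-methylbut-2-enoate (C6 angelate cis to the C1 substituent) | C=C(OS(=O)(=O)C(F)(F)F)[C@@H]1CC=C(C)C(=O)[C@@H]1OC(=O)/C(C)=C\C | intermediate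
8 | (1R,2S,6R)-2-hydroxy-3-methyl-6-{1-[(trifluoromethanesulfonyl)oxy]ethenyl}cyclohex-3-en-1-yl (2Z)-2-methylbut-2-enoate (C5–OH cis to the C6 ester) | C=C(OS(=O)(=O)C(F)(F)F)[C@@H]1CC=C(C)[C@H](O)[C@@H]1OC(=O)/C(C)=C\C | intermediate
9 | (1R,2R,3S,6R)-3-hydroperoxy-2-hydroxy-3-methyl-6-{1-[(trifluoromethanesulfonyl)oxy]ethenyl}cyclohex-4-en-1-yl (2Z)-2-methylbut-2-enoate | C=C(OS(=O)(=O)C(F)(F)F)[C@@H]1C=C[C@](C)(OO)[C@H](O)[C@@H]1OC(=O)/C(C)=C\C | intermediate
10 | (1R,2R,3S,6R)-2,3-dihydroxy-3-methyl-6-{1-[(trifluoromethanesulfonyl)oxy]ethenyl}cyclohex-4-en-1-yl (2Z)-2-methylbut-2-enoate | C=C(OS(=O)(=O)C(F)(F)F)[C@@H]1C=C[C@](C)(O)[C@H](O)[C@@H]1OC(=O)/C(C)=C\C | intermediate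
11 | trans-diaxial iodo angelate: 10 after addition of iodine at C2 (α, cis to the C1 substituent) and angeloyloxy at C3 (β) | C=C(OS(=O)(=O)C(F)(F)F)[C@@H]1[C@H](I)[C@@H](OC(=O)/C(C)=C\C)[C@](C)(O)[C@H](O)[C@@H]1OC(=O)/C(C)=C\C | intermediate
12 | acyloxonium ion: 2-[(Z)-but-2-en-2-yl]-1,3-dioxolan-2-ylium cis-fused through the β oxygens on C2 and C3 | C=C(OS(=O)(=O)C(F)(F)F)[C@@H]1[C@@H](OC(/C(C)=C\C)=[O+]2)[C@@H]2[C@](C)(O)[C@H](O)[C@@H]1OC(=O)/C(C)=C\C | intermediate
13 | (1R,2R,3R,4R,5R,6R)-2,3,6-trihydroxy-2-methyl-5-{1-[(trifluoromethanesulfonyl)oxy]ethenyl}cyclohexane-1,4-diyl bis[(2Z)-2-methylbut-2-enoate] (ring fragment) | C=C(OS(=O)(=O)C(F)(F)F)[C@@H]1[C@@H](O)[C@@H](OC(=O)/C(C)=C\C)[C@](C)(O)[C@H](O)[C@@H]1OC(=O)/C(C)=C\C | intermediate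
14 | D-malic acid [(R)-2-hydroxybutanedioic acid] | OC(=O)C[C@@H](O)C(O)=O | starting material
15 | 2-[(4R)-2,2-dimethyl-5-oxo-1,3-dioxolan-4-yl]acetic acid | CC1(C)O[C@H](CC(=O)O)C(=O)O1 | intermediate
16 | (3R)-3,4-dihydroxy-4-methylpentanoic acid | OC(=O)C[C@@H](O)C(C)(C)O | intermediate
17 | (4R)-4-hydroxy-5,5-dimethyloxolan-2-one | O=C1C[C@@H](O)C(C)(C)O1 | intermediate
18 | (3R)-2,2-dimethyl-5-oxooxolan-3-yl (2Z)-2-methylbut-2-enoate | O=C1C[C@@H](OC(=O)/C(C)=C\C)C(C)(C)O1 | intermediate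
19 | (3R)-5-hydroxy-2,2-dimethyloxolan-3-yl (2Z)-2-methylbut-2-enoate (lactol, anomer mixture) | OC1C[C@@H](OC(=O)/C(C)=C\C)C(C)(C)O1 | intermediate
20 | (3R)-2-hydroxy-2-methyl-5-oxopentan-3-yl (2Z)-2-methylbut-2-enoate (open-chain tautomer of 19) | O=CC[C@@H](OC(=O)/C(C)=C\C)C(C)(C)O | intermediate
21 | CNP0172182.1, (1R,2R,3R,4R,5R,6R)-2,3,6-trihydroxy-5-{(3R,5R)-3,6-dihydroxy-6-methyl-5-{[(2Z)-2-methylbut-2-enoyl]oxy}hept-1-en-2-yl}-2-methylcyclohexane-1,4-diyl bis[(2Z)-2-methylbut-2-enoate] | C=C([C@@H]1[C@@H](O)[C@@H](OC(=O)/C(C)=C\C)[C@](C)(O)[C@H](O)[C@@H]1OC(=O)/C(C)=C\C)[C@H](O)C[C@@H](OC(=O)/C(C)=C\C)C(C)(C)O | target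

## Step count and risks

Total step count: 13 (steps 1–8 ring fragment, steps 9–12 side-chain fragment, step 13 union).
Longest linear sequence: 9 (steps 1–8, then 13).

The three steps most likely to fail:

**Step 13 (proposed new electrochemical coupling).** The lactol may not supply enough free aldehyde, the catalysts may be sequestered by the polyol, or the C8 selectivity may be low. The fallback uses known chemistry, sets out from 19 and returns at 21. Lactol 19 is opened with propane-1,3-dithiol and BF3·OEt2 to the dithiane alcohol F6. Its tertiary hydroxyl is silylated with TESOTf and 2,6-lutidine to the triethylsilyl ether F7. I2/NaHCO3 in aqueous acetone unmasks the open-chain β-acyloxy aldehyde F8. F8 is coupled with 13 under the classical stoichiometric Nozaki–Hiyama–Kishi conditions (CrCl2, catalytic NiCl2, DMSO, rt) to the silyl-protected coupling product F9, and HF·pyridine then gives 21.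

**Step 8 (Woodward–Prévost with silver angelate).** Risks are Z-to-E isomerisation in the acyloxonium ion, the wrong iodonium face, or the ester ending on C2. The fallback sets out from 10 and returns at 13. Catalytic OsO4 with NMO dihydroxylates C2=C3 from the β face (anti to the C1 substituent and to the allylic C4–OH) to the tetraol F3. TESCl/imidazole silylates the two equatorial secondary hydroxyls (C2 and C5) to the bis-silyl ether F4. Yamaguchi angeloylation of the remaining axial C3–OH gives the diangelate F5, and HF·pyridine returns 13.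

**Step 7 (singlet-oxygen ene).** Risks are attack from the β face or hydrogen abstraction from the C4 methyl. The fallback sets out from 8 and returns at 10. VO(acac)2/t-BuOOH epoxidation directed by the C5–OH gives the α epoxy alcohol F1. NaSePh (from PhSeSePh and NaBH4, EtOH) opens it trans-diaxially at C3 to the hydroxy selenide F2. Oxidation with H2O2/pyridine and selenoxide syn-elimination toward C2 then gives 10.

Further compounds
F1 | step 7 | 3,4-epoxide of 8, epoxide oxygen α (cis to the C5–OH and to the C6 angelate) | C=C(OS(=O)(=O)C(F)(F)F)[C@@H]1C[C@@H]2O[C@]2(C)[C@H](O)[C@@H]1OC(=O)/C(C)=C\C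
F2 | step 7 | C3 β-phenylselanyl C4,C5 α-diol (hydroxy selenide from F1) | C=C(OS(=O)(=O)C(F)(F)F)[C@@H]1C[C@@H]([Se]c2ccccc2)[C@](C)(O)[C@H](O)[C@@H]1OC(=O)/C(C)=C\C
F3 | step 8 | C2,C3 β-cis-diol of 10 (tetraol mono-angelate) | C=C(OS(=O)(=O)C(F)(F)F)[C@@H]1[C@@H](O)[C@@H](O)[C@](C)(O)[C@H](O)[C@@H]1OC(=O)/C(C)=C\C
F4 | step 8 | C2,C5-bis(triethylsilyl) ether of F3 | C=C(OS(=O)(=O)C(F)(F)F)[C@@H]1[C@@H](O[Si](CC)(CC)CC)[C@@H](O)[C@](C)(O)[C@H](O[Si](CC)(CC)CC)[C@@H]1OC(=O)/C(C)=C\C
F5 | step 8 | C2,C5-bis(triethylsilyl) ether of 13 (C3,C6 diangelate) | C=C(OS(=O)(=O)C(F)(F)F)[C@@H]1[C@@H](O[Si](CC)(CC)CC)[C@@H](OC(=O)/C(C)=C\C)[C@](C)(O)[C@H](O[Si](CC)(CC)CC)[C@@H]1OC(=O)/C(C)=C\C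
F6 | step 13 | (2R)-1-(1,3-dithian-2-yl)-3-hydroxy-3-methylbutan-2-yl (2Z)-2-methylbut-2-enoate | C1CSC(SC1)C[C@@H](OC(=O)/C(C)=C\C)C(C)(C)O
F7 | step 13 | (2R)-1-(1,3-dithian-2-yl)-3-methyl-3-[(triethylsilyl)oxy]butan-2-yl (2Z)-2-methylbut-2-enoate | C1CSC(SC1)C[C@@H](OC(=O)/C(C)=C\C)C(C)(C)O[Si](CC)(CC)CC
F8 | step 13 | (3R)-2-methyl-5-oxo-2-[(triethylsilyl)oxy]pentan-3-yl (2Z)-2-methylbut-2-enoate | O=CC[C@@H](OC(=O)/C(C)=C\C)C(C)(C)O[Si](CC)(CC)CC
F9 | step 13 | C11 triethylsilyl ether of 21 | C=C([C@@H]1[C@@H](O)[C@@H](OC(=O)/C(C)=C\C)[C@](C)(O)[C@H](O)[C@@H]1OC(=O)/C(C)=C\C)[C@H](O)C[C@@H](OC(=O)/C(C)=C\C)C(C)(C)O[Si](CC)(CC)CC
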